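**Retrosynthetic overview**
1. The target comes from a final hydrogenation (C=C and two benzyl ethers) of a bis-benzyl formyl acetate. Its CHO is put in late by Vilsmeier–Haack formylation para to OMe, after acetylation, so the hydroxy aldehyde can never close to a lactol.
2. The C11 tail comes from olefin cross-metathesis of a homoallylic acetate with 1-decene.
3. Key carbon–carbon bond (C2–C3 of the side chain, sets the R carbinol): Brown asymmetric allylboration of an arylacetaldehyde with (+)-Ipc2B(allyl).
4. The arylacetaldehyde comes from Lemieux–Johnson cleavage of an allylarene, made from vanillin by O-allylation, aromatic Claisen rearrangement, Dakin oxidation and dibenzylation.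
5. No ring is built; the benzene ring is carried through from vanillin.

Assumption: (+)-B-allyldiisopinocampheylborane is bought as its 1 molar pentane solution, and the metathesis product is carried as an E/Z mixture (drawn E) because the double bond is hydrogenated at the end.

**Route**

Step 1
Reactants: 1 vanillin; 2 allyl bromide
Product: 3 4-(allyloxy)-3-methoxybenzaldehyde
Conditions: K2CO3 (1.5 equiv), acetone, reflux
Reagents that add atoms: none
Why: Williamson ether synthesis, the vanillin phenoxide displaces bromide from the unhindered allylic halide.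

Step 2
Reactants: 3 4-(allyloxy)-3-methoxybenzaldehyde
Product: 5 3-allyl-4-hydroxy-5-methoxybenzaldehyde (5-allylvanillin), via ortho-dienone 4 (not isolated)
Conditions: N,N-diethylaniline, 195 °C, N2
Reagents that add atoms: none
Why: aromatic Claisen rearrangement; the [3,3] shift can only reach the one free ortho carbon (the other bears OMe) and the dienone tautomerises to the phenol.

Step 3
Reactants: 5 3-allyl-4-hydroxy-5-methoxybenzaldehyde
Product: 7 2-allyl-6-methoxybenzene-1,4-diol, via aryl formate 6 (not isolated)
Conditions: 30% H2O2 (1.3 equiv), aq NaOH (2.2 equiv), THF, 0 °C to rt, N2; then dilute HCl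
Reagents that add atoms: hydrogen peroxide, OO
Why: Dakin oxidation of a para-hydroxybenzaldehyde (hydroperoxide addition, aryl migration, saponification of the formate in the same pot); alkaline peroxide leaves the isolated alkene alone.

Step 4
Reactants: 7 2-allyl-6-methoxybenzene-1,4-diol
Product: 8 1-allyl-2,5-bis(benzyloxy)-3-methoxybenzene
Conditions: BnBr (2.5 equiv), K2CO3 (3 equiv), DMF, 60 °C, argon (crude 7 used at once)
Reagents that add atoms: benzyl bromide, BrCc1ccccc1
Why: double Williamson benzylation; carbonate is too weak to move the allyl double bond into conjugation, and air is excluded to keep the hydroquinone from oxidising.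

Step 5
Reactants: 8 1-allyl-2,5-bis(benzyloxy)-3-methoxybenzene
Product: 10 2-[2,5-bis(benzyloxy)-3-methoxyphenyl]acetaldehyde, via 1,2-diol 9 (not isolated)
Conditions: OsO4 (2 mol%), NaIO4 (4 equiv), 2,6-lutidine (2 equiv), dioxane/H2O 3:1, rt; crude aldehyde used at once
Reagents that add atoms: osmium tetroxide OsO4, O=[Os](=O)(=O)=O; sodium periodate NaIO4, [Na+].[O-]I(=O)(=O)=O
Why: Lemieux–Johnson oxidation (catalytic dihydroxylation, then periodate glycol cleavage); the lutidine buffer suppresses over-oxidation, and the electron-rich ring survives where ozone might attack it.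

Step 6
Reactants: 10 2-[2,5-bis(benzyloxy)-3-methoxyphenyl]acetaldehyde; 11 (+)-B-allyldiisopinocampheylborane
Product: 13 (R)-1-[2,5-bis(benzyloxy)-3-methoxyphenyl]pent-4-en-2-ol, via borinate ester 12 (not isolated)
Conditions: 11 (1.3 equiv), Et2O/pentane, −78 °C, 2 h; then aq NaOH, 30% H2O2, 0 °C to rt
Reagents that add atoms: none
Why: Brown asymmetric allylboration through a chair Zimmerman–Traxler transition state; the reagent from (−)-α-pinene delivers allyl to the Re face of the aldehyde, which is R here because CH2Ar outranks allyl.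

Step 7
Reactants: 13 (R)-1-[2,5-bis(benzyloxy)-3-methoxyphenyl]pent-4-en-2-ol
Product: 14 (R)-1-[2,5-bis(benzyloxy)-3-methoxyphenyl]pent-4-en-2-yl acetate
Conditions: Ac2O (1.5 equiv), pyridine, DMAP (5 mol%), CH2Cl2, rt
Reagents that add atoms: acetic anhydride, CC(=O)OC(C)=O
Why: DMAP-catalysed O-acylation, which does not touch the C–O bond and so keeps the R configuration.

Step 8
Reactants: 14 (R)-1-[2,5-bis(benzyloxy)-3-methoxyphenyl]pent-4-en-2-yl acetate; 15 1-decene
Product: 16 (R,E)-1-[2,5-bis(benzyloxy)-3-methoxyphenyl]tridec-4-en-2-yl acetate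
Conditions: second-generation Grubbs catalyst (3 mol%), 15 (4 equiv), CH2Cl2, 40 °C
Reagents that add atoms: none
Why: olefin cross-metathesis of two unhindered terminal alkenes, driven by loss of ethylene and by the excess of 1-decene; alkene geometry does not matter.

Step 9
Reactants: 16 (R,E)-1-[2,5-bis(benzyloxy)-3-methoxyphenyl]tridec-4-en-2-yl acetate
Product: 18 (R,E)-1-[3,6-bis(benzyloxy)-2-formyl-5-methoxyphenyl]tridec-4-en-2-yl acetate, via aryl iminium salt 17 (not isolated)
Conditions: POCl3 (2.5 equiv), DMF, 0 °C to 60 °C; then aq NaOAc, rt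
Reagents that add atoms: N,N-dimethylformamide, CN(C)C=O; water, O
Why: Vilsmeier–Haack formylation; of the two free ring carbons the one para to OMe and ortho to OBn is the site 1,2,4-trialkoxybenzenes always use, while the other lies between two alkoxy groups and is shielded.

Step 10
Reactants: 18 (R,E)-1-[3,6-bis(benzyloxy)-2-formyl-5-methoxyphenyl]tridec-4-en-2-yl acetate
Product: 19 (R)-1-(2-formyl-3,6-dihydroxy-5-methoxyphenyl)tridecan-2-yl acetate (target)
Conditions: H2 (1 atm), 10% Pd/C, EtOAc, rt, stopped at full debenzylation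
Reagents that add atoms: none
Why: catalytic hydrogenation and hydrogenolysis saturate the alkene and cleave both benzyl ethers; the electron-rich, hindered salicylaldehyde carbonyl and the acetate are slow to reduce under these conditions, and the stereocentre is not involved.

**Compound list**
1 | vanillin (4-hydroxy-3-methoxybenzaldehyde) | COc1cc(C=O)ccc1O | starting material
2 | allyl bromide | C=CCBr | starting material
3 | 4-(allyloxy)-3-methoxybenzaldehyde | C=CCOc1ccc(C=O)cc1OC | intermediate
4 | 6-allyl-4-formyl-2-methoxycyclohexa-2,4-dien-1-one (racemic ortho-dienone) | COC1=CC(C=O)=CC(CC=C)C1=O | intermediate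
5 | 3-allyl-4-hydroxy-5-methoxybenzaldehyde | COc1cc(C=O)cc(CC=C)c1O | intermediate
6 | 3-allyl-4-hydroxy-5-methoxyphenyl formate | COc1cc(OC=O)cc(CC=C)c1O | intermediate
7 | 2-allyl-6-methoxybenzene-1,4-diol | COc1cc(O)cc(CC=C)c1O | intermediate
8 | 1-allyl-2,5-bis(benzyloxy)-3-methoxybenzene | COc1cc(OCc2ccccc2)cc(CC=C)c1OCc1ccccc1 | intermediate
9 | 3-[2,5-bis(benzyloxy)-3-methoxyphenyl]propane-1,2-diol (racemic) | COc1cc(OCc2ccccc2)cc(CC(O)CO)c1OCc1ccccc1 | intermediate
10 | 2-[2,5-bis(benzyloxy)-3-methoxyphenyl]acetaldehyde | COc1cc(OCc2ccccc2)cc(CC=O)c1OCc1ccccc1 | intermediate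
11 | (+)-B-allyldiisopinocampheylborane, both isopinocampheyl groups from (−)-α-pinene | C=CCB([C@H]1C[C@H]2C[C@@H]([C@@H]1C)C2(C)C)[C@H]1C[C@H]2C[C@@H]([C@@H]1C)C2(C)C | starting material
12 | (R)-1-[2,5-bis(benzyloxy)-3-methoxyphenyl]pent-4-en-2-yl diisopinocampheylborinate | C=CC[C@@H](OB([C@H]1C[C@H]2C[C@@H]([C@@H]1C)C2(C)C)[C@H]1C[C@H]2C[C@@H]([C@@H]1C)C2(C)C)Cc1cc(OCc2ccccc2)cc(OC)c1OCc1ccccc1 | intermediate
13 | (R)-1-[2,5-bis(benzyloxy)-3-methoxyphenyl]pent-4-en-2-ol | C=CC[C@@H](O)Cc1cc(OCc2ccccc2)cc(OC)c1OCc1ccccc1 | intermediate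
14 | (R)-1-[2,5-bis(benzyloxy)-3-methoxyphenyl]pent-4-en-2-yl acetate | C=CC[C@@H](OC(C)=O)Cc1cc(OCc2ccccc2)cc(OC)c1OCc1ccccc1 | intermediate
15 | 1-decene | C=CCCCCCCCC | starting material
16 | (R,E)-1-[2,5-bis(benzyloxy)-3-methoxyphenyl]tridec-4-en-2-yl acetate | CCCCCCCC/C=C/C[C@@H](OC(C)=O)Cc1cc(OCc2ccccc2)cc(OC)c1OCc1ccccc1 | intermediate
17 | N-{[2-((R,E)-2-acetoxytridec-4-en-1-yl)-3,6-bis(benzyloxy)-4-methoxyphenyl]methylidene}-N-methylmethanaminium dichlorophosphate | CCCCCCCC/C=C/C[C@@H](OC(C)=O)Cc1c(C=[N+](C)C)c(OCc2ccccc2)cc(OC)c1OCc1ccccc1.[O-]P(=O)(Cl)Cl | intermediate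
18 | (R,E)-1-[3,6-bis(benzyloxy)-2-formyl-5-methoxyphenyl]tridec-4-en-2-yl acetate | CCCCCCCC/C=C/C[C@@H](OC(C)=O)Cc1c(C=O)c(OCc2ccccc2)cc(OC)c1OCc1ccccc1 | intermediate
19 | (R)-1-(2-formyl-3,6-dihydroxy-5-methoxyphenyl)tridecan-2-yl acetate | CCCCCCCCCCC[C@H](Cc1c(O)c(OC)cc(O)c1C=O)OC(C)=O | target

**Step count and risks**

Total step count: 10. Longest linear sequence: 10 steps (1 to 19).

The three steps most likely to fail:

Step 6. The arylacetaldehyde is enolisable and the enantiomeric excess may fall short of what is needed. The fallback sets out from 10 and comes back at 14, using resolution in place of reagent control. Barbier allylation of 10 (allyl bromide 2, Zn dust, THF/saturated aq NH4Cl, 0 °C) gives racemic 1-[2,5-bis(benzyloxy)-3-methoxyphenyl]pent-4-en-2-ol F1. Burkholderia cepacia lipase and vinyl acetate in MTBE at 30 °C acetylate the R enantiomer (Kazlauskas rule, CH2Ar as the large group and allyl as the medium one) and give 14 directly at about half conversion. The recovered (S)-1-[2,5-bis(benzyloxy)-3-methoxyphenyl]pent-4-en-2-ol F2 is converted to 14 as well by Mitsunobu inversion (PPh3, DIAD, AcOH, THF, 0 °C), so both halves converge.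

Step 9. The ring carbon to be formylated sits between a benzyloxy group and the branched side chain, so the reaction may be slow or leak to the carbon between the two oxygens. The fallback sets out from 16 and comes back at 19, reversing the order and changing the mode of formylation. Hydrogenation of 16 (H2, 10% Pd/C, EtOAc, rt) saturates the alkene and removes both benzyl groups to give the hydroquinone (R)-1-(2,5-dihydroxy-3-methoxyphenyl)tridecan-2-yl acetate F3. Magnesium-phenoxide-directed ortho-formylation (anhydrous MgCl2, Et3N, paraformaldehyde, MeCN, reflux, argon) then gives 19. The hydroxyl next to the side chain has no free ortho carbon, so only the other hydroxyl can direct. Of its two ortho carbons, the one para to OMe is electronically preferred and is now flanked by a small OH instead of OBn. This fallback relieves crowding more than it changes the intrinsic site preference, so the regiochemistry would need to be confirmed by NOE or HMBC.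

Step 10. The aldehyde may be over-reduced, or the hindered benzyl ether may cleave slowly. The fallback sets out from 18 and comes back at 19, separating alkene reduction from a non-reductive ether cleavage. Homogeneous hydrogenation (H2, RhCl(PPh3)3 5 mol%, benzene/EtOH, rt) reduces only the alkene and gives (R)-1-[3,6-bis(benzyloxy)-2-formyl-5-methoxyphenyl]tridecan-2-yl acetate F4. BCl3 with pentamethylbenzene in CH2Cl2 at −78 °C then removes both benzyl groups as cations trapped by the scavenger and gives 19; at this temperature the acetate and the methyl ether para to the aldehyde should survive.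

**Further compounds**
F1 | step 6 | racemic 1-[2,5-bis(benzyloxy)-3-methoxyphenyl]pent-4-en-2-ol | C=CCC(O)Cc1cc(OCc2ccccc2)cc(OC)c1OCc1ccccc1
F2 | step 6 | (S)-1-[2,5-bis(benzyloxy)-3-methoxyphenyl]pent-4-en-2-ol | C=CC[C@H](O)Cc1cc(OCc2ccccc2)cc(OC)c1OCc1ccccc1
F3 | step 9 | (R)-1-(2,5-dihydroxy-3-methoxyphenyl)tridecan-2-yl acetate | CCCCCCCCCCC[C@H](Cc1cc(O)cc(OC)c1O)OC(C)=O
F4 | step 10 | (R)-1-[3,6-bis(benzyloxy)-2-formyl-5-methoxyphenyl]tridecan-2-yl acetate | CCCCCCCCCCC[C@H](Cc1c(C=O)c(OCc2ccccc2)cc(OC)c1OCc1ccccc1)OC(C)=O
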